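**Retrosynthetic overview**
- Final move: one BCl3 operation frees 5-OH (a peri methyl ether) and 2′-OH/4′-OH (benzyl ethers) of a fully protected flavone.
- Key disconnection: C2 of the pyranone ring C is cut from C1′ (ring B), C3 and O1 at once and becomes carbon monoxide. A ring-B aryl bromide and a ring-A o-hydroxyacetophenone remain, and both are joined with CO in one Pd-catalysed three-component operation.
- Enabling feature: C2 is a single ketone-level carbon between aryl carbon C1′, acetyl-derived C3 and phenol oxygen O1. C1′–C2 (CO insertion), C2–C3 (acyl shift) and O1–C2 (cyclodehydration) can therefore follow each other in one flask. The oxygen pattern of ring A is mirror-symmetric about the C4a···C7 axis, so opening and reclosure of ring C through the A-ring oxygens is degenerate.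
- Ring order: rings A and B are bought as arenes (3,4,5-trimethoxyphenol, 4-bromoresorcinol). Ring C is the only ring built, in the key step.
- Fragment work: ring A by C-acetylation, bromination of the last free CH and Cu-catalysed methoxylation; ring B by double O-benzylation.

Key step: step 5

Remark on the chemistry: the target has no stereocentre and no hindered axis (the C2–C1′ bond rotates freely). It is therefore achiral, and no step has to set configuration.

**Step 1**
Reactants: 1 3,4,5-trimethoxyphenol
Product: 2 1-(6-hydroxy-2,3,4-trimethoxyphenyl)ethan-1-one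
Conditions: Ac2O (1.2 equiv), BF3·OEt2 (as medium), 80 °C; then H2O
Reagents that add atoms: acetic anhydride, CC(=O)OC(C)=O
Why: Friedel–Crafts C-acetylation (through the O-acetate and a Fries shift) of a very electron-rich phenol goes ortho to the OH, the two ortho positions are equivalent, and the chelated ketone that forms deactivates the ring against a second acylation.

**Step 2**
Reactants: 2 1-(6-hydroxy-2,3,4-trimethoxyphenyl)ethan-1-one
Product: 3 1-(3-bromo-2-hydroxy-4,5,6-trimethoxyphenyl)ethan-1-one
Conditions: NBS (1.05 equiv), MeCN, 0 °C to rt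
Reagents that add atoms: N-bromosuccinimide, O=C1CCC(=O)N1Br
Why: Electrophilic aromatic bromination can only take the single free ring position, which is ortho to the phenol OH and far more reactive than the enol of the hindered acetyl group.

**Step 3**
Reactants: 3 1-(3-bromo-2-hydroxy-4,5,6-trimethoxyphenyl)ethan-1-one
Product: 4 1-(2-hydroxy-3,4,5,6-tetramethoxyphenyl)ethan-1-one
Conditions: NaOMe (25% in MeOH, 5 equiv), CuBr (20 mol%), DMF, 110 °C; then 1 M HCl
Reagents that add atoms: sodium methoxide, [Na+].[O-]C
Why: Copper-catalysed Ullmann-type methoxylation of an aryl bromide ortho to a phenoxide is the reaction type that turns 5-bromovanillin into syringaldehyde, and the ketone is shielded from aldol chemistry by its two ortho substituents and its conjugation with the phenoxide.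

**Step 4**
Reactants: 5 4-bromobenzene-1,3-diol (4-bromoresorcinol)
Product: 6 2,4-bis(benzyloxy)-1-bromobenzene
Conditions: BnBr (2.2 equiv), K2CO3 (2.5 equiv), DMF, 60 °C
Reagents that add atoms: benzyl bromide, BrCc1ccccc1
Why: Williamson ether synthesis caps both phenols as benzyl ethers, which withstand DBU, Pd(0) and CO at 120 °C and keep the ring-B oxygens from acting as nucleophiles in step 5.

**Step 5**
Reactants: 4 1-(2-hydroxy-3,4,5,6-tetramethoxyphenyl)ethan-1-one (1.2 equiv); 6 2,4-bis(benzyloxy)-1-bromobenzene
Product: 10 2-[2,4-bis(benzyloxy)phenyl]-5,6,7,8-tetramethoxy-4H-chromen-4-one, via aryl ester 7 (not isolated), via beta-diketone 8 (not isolated), via cyclic hemiketal 9 (not isolated)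
Conditions: CO (10 bar), Pd(OAc)2 (2 mol%), dppb (4 mol%), DBU (3 equiv), DMF, 120 °C
Reagents that add atoms: carbon monoxide, [C-]#[O+]
Why: Pd(0) inserts into the C–Br bond of 6, CO migrates into the aryl–Pd bond (this creates the bond from C1′ of ring B to the future C2), and the aroyl–Pd species is intercepted by the DBU-generated phenoxide of 4 to give ester 7. DBU then drives a Baker–Venkataraman O-to-C acyl shift through the acetyl enolate to diketone 8 (C2–C3 bond), the phenol of 8 adds to the aroyl carbonyl in a 6-exo-trig closure to hemiketal 9 (O1–C2 bond), and loss of water gives the pyranone ring C of 10. The closest known reaction type is the palladium-catalysed carbonylative synthesis of flavones from aryl bromides and 2-hydroxyacetophenones, supported by the carbonylative α-arylation of ketones, which would reach the same diketone 8 if the enolate rather than the phenoxide captured the acyl-palladium. No stereocentre persists, because C2 of 9 is transient and becomes sp2 on dehydration. The step needs a single carbonylation and a single direction of ring closure: 4 offers one free OH and one enolisable CH3, both ring-B oxygens are benzylated so that only the A-ring phenol can close onto the diketone, and the slight excess of 4 disfavours a second aroylation at C3. The electron-rich, ortho-substituted bromide is the slow partner, which is why a chelating alkyl-bridged diphosphine, 120 °C and CO pressure are chosen.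

**Step 6**
Reactants: 10 2-[2,4-bis(benzyloxy)phenyl]-5,6,7,8-tetramethoxy-4H-chromen-4-one
Product: 11 tamadone, 2-(2,4-dihydroxyphenyl)-5-hydroxy-6,7,8-trimethoxy-4H-chromen-4-one
Conditions: BCl3 (6 equiv), pentamethylbenzene (6 equiv), CH2Cl2, −78 °C to 0 °C; then H2O
Reagents that add atoms: none
Why: BCl3 chelates between the C4 carbonyl oxygen and the 5-OMe oxygen and cleaves only that methyl ether (chelation-controlled peri-demethylation), the benzyl ethers ionise already at −78 °C with their cations trapped by pentamethylbenzene (Friedel–Crafts scavenging) so that ring B is not C-benzylated, and the 6-, 7- and 8-OMe groups, which have no chelating carbonyl neighbour, should survive at or below 0 °C in this anhydrous medium, which also gives ring C no chance to open.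

**Compound list**
1 | 3,4,5-trimethoxyphenol | COc1cc(O)cc(OC)c1OC | starting material
2 | 1-(6-hydroxy-2,3,4-trimethoxyphenyl)ethan-1-one | CC(=O)c1c(O)cc(OC)c(OC)c1OC | intermediate
3 | 1-(3-bromo-2-hydroxy-4,5,6-trimethoxyphenyl)ethan-1-one | CC(=O)c1c(O)c(Br)c(OC)c(OC)c1OC | intermediate
4 | 1-(2-hydroxy-3,4,5,6-tetramethoxyphenyl)ethan-1-one | CC(=O)c1c(O)c(OC)c(OC)c(OC)c1OC | intermediate
5 | 4-bromobenzene-1,3-diol (4-bromoresorcinol) | Oc1ccc(Br)c(O)c1 | starting material
6 | 2,4-bis(benzyloxy)-1-bromobenzene | Brc1ccc(OCc2ccccc2)cc1OCc1ccccc1 | intermediate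
7 | 2-acetyl-3,4,5,6-tetramethoxyphenyl 2,4-bis(benzyloxy)benzoate (not isolated) | CC(=O)c1c(OC(=O)c2ccc(OCc3ccccc3)cc2OCc2ccccc2)c(OC)c(OC)c(OC)c1OC | intermediate
8 | 1-[2,4-bis(benzyloxy)phenyl]-3-(2-hydroxy-3,4,5,6-tetramethoxyphenyl)propane-1,3-dione (not isolated) | COc1c(OC)c(OC)c(C(=O)CC(=O)c2ccc(OCc3ccccc3)cc2OCc2ccccc2)c(O)c1OC | intermediate
9 | 2-[2,4-bis(benzyloxy)phenyl]-2-hydroxy-5,6,7,8-tetramethoxychroman-4-one (racemic, not isolated) | COc1c(OC)c(OC)c2c(c1OC)OC(O)(CC2=O)c1ccc(OCc2ccccc2)cc1OCc1ccccc1 | intermediate
10 | 2-[2,4-bis(benzyloxy)phenyl]-5,6,7,8-tetramethoxy-4H-chromen-4-one | COc1c(OC)c(OC)c2c(=O)cc(-c3ccc(OCc4ccccc4)cc3OCc3ccccc3)oc2c1OC | intermediate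
11 | tamadone, 2-(2,4-dihydroxyphenyl)-5-hydroxy-6,7,8-trimethoxy-4H-chromen-4-one (achiral) | COc1c(OC)c(O)c2c(=O)cc(-c3ccc(O)cc3O)oc2c1OC | target

**Total step count:** 6. **Longest linear sequence:** 5 (steps 1, 2, 3, 5, 6).

**Steps most likely to fail**

**Step 5.**
- *Risk:* Oxidative addition of the electron-rich, ortho-alkoxy bromide may be slow. The catalyst may aggregate under CO. The sequence may stall after the acyl shift, or a second aroylation at C3 may compete.
- *Fallback:* it sets out from 4 and 6 and returns at 10. Ring C is closed first, and the same C2–C1′ bond is then made on the finished chromone.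
  - Condensation of 4 with DMF dimethyl acetal (toluene, 100 °C) should give the enaminone (E)-3-(dimethylamino)-1-(2-hydroxy-3,4,5,6-tetramethoxyphenyl)prop-2-en-1-one F1.
  - F1 should cyclise with aqueous HCl in CH2Cl2 to 5,6,7,8-tetramethoxy-4H-chromen-4-one F2.
  - Bromide 6 is borylated (B2(OH)4, XPhos-Pd precatalyst, KOAc, EtOH, 80 °C) to [2,4-bis(benzyloxy)phenyl]boronic acid F3.
  - Pd(II)-catalysed conjugate addition of F3 to C2 of F2 (Pd(TFA)2, 2,2′-bipyridine, AcOH/THF/H2O, 60 °C) should give the racemic flavanone 2-[2,4-bis(benzyloxy)phenyl]-5,6,7,8-tetramethoxychroman-4-one F4.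
  - Dehydrogenation of F4 (cat. I2, DMSO, 110 °C) leads to 10.

**Step 6.**
- *Risk:* A further methyl group may be lost, either next to the freshly liberated 5-OH or at the crowded central 7-position. Ring B may be C-benzylated if cation trapping is too slow.
- *Fallback:* it sets out from 10 and returns at 11. The single Lewis-acid operation is replaced by two orthogonal deprotections.
  - Magnesium iodide etherate (toluene/Et2O, 70 °C) is too weak to attack an unchelated ether. It should remove only the peri methyl group and give 2-[2,4-bis(benzyloxy)phenyl]-5-hydroxy-6,7,8-trimethoxy-4H-chromen-4-one F5.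
  - Neutral hydrogenolysis of F5 (H2, 1 atm, Pd/C, EtOAc/MeOH, rt) then removes both benzyl groups and gives 11, so the 2′-OH is never exposed to acid.

**Step 3.**
- *Risk:* Reductive loss of bromine may compete with C–O coupling, and the methyl ketone may self-condense under base at 110 °C.
- *Fallback:* it sets out from 2 and returns at 4. It avoids both the halide and copper.
  - Duff formylation of 2 (hexamethylenetetramine, TFA, 85 °C; then aqueous HCl) at the only free ring CH should give 3-acetyl-2-hydroxy-4,5,6-trimethoxybenzaldehyde F6.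
  - Dakin oxidation of F6 (H2O2, aqueous NaOH, 0 °C, under N2) attacks the aldehyde in preference to the hindered ketone and should give 1-(2,3-dihydroxy-4,5,6-trimethoxyphenyl)ethan-1-one F7.
  - Methylation of F7 (MeI, 1 equiv, Li2CO3, DMF, rt) should take the unchelated 3-OH and leave the ketone-bound 2-OH free, which gives 4.

**Further compounds**
F1 | step 5 | (E)-3-(dimethylamino)-1-(2-hydroxy-3,4,5,6-tetramethoxyphenyl)prop-2-en-1-one | CN(C)/C=C/C(=O)c1c(O)c(OC)c(OC)c(OC)c1OC
F2 | step 5 | 5,6,7,8-tetramethoxy-4H-chromen-4-one | COc1c(OC)c(OC)c2c(=O)ccoc2c1OC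
F3 | step 5 | [2,4-bis(benzyloxy)phenyl]boronic acid | OB(O)c1ccc(OCc2ccccc2)cc1OCc1ccccc1
F4 | step 5 | 2-[2,4-bis(benzyloxy)phenyl]-5,6,7,8-tetramethoxychroman-4-one (racemic) | COc1c(OC)c(OC)c2c(c1OC)OC(CC2=O)c1ccc(OCc2ccccc2)cc1OCc1ccccc1
F5 | step 6 | 2-[2,4-bis(benzyloxy)phenyl]-5-hydroxy-6,7,8-trimethoxy-4H-chromen-4-one | COc1c(OC)c(O)c2c(=O)cc(-c3ccc(OCc4ccccc4)cc3OCc3ccccc3)oc2c1OC
F6 | step 3 | 3-acetyl-2-hydroxy-4,5,6-trimethoxybenzaldehyde | CC(=O)c1c(O)c(C=O)c(OC)c(OC)c1OC
F7 | step 3 | 1-(2,3-dihydroxy-4,5,6-trimethoxyphenyl)ethan-1-one | CC(=O)c1c(O)c(O)c(OC)c(OC)c1OC
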